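The numbers are invented; what happens was integrated by code.

I read the flask at 15 h and ask how far the gas feed has got by then against the Q charged.

Q 0.10 M; J 6.9 mM (held); time 15 h

    J ⇌ L, rate k1*(csat - [L]) (k1 = 5.51 × 10⁻⁴ s⁻¹, csat = 6.9 mM)
    Q + L → Q.L (k2 = 0.101 M⁻¹ s⁻¹)
    L + Q.L → L.Q.L (k3 = 0.00417 M⁻¹ s⁻¹)
    2 L → L2 (k4 = 0.00372 M⁻¹ s⁻¹)

1. Q.L at 15 h, in percent of the Q charged
2. concentration of L in solution at 15 h, in percent of saturation

- for a step with 2 of a species take k times the square, and two of it per event
- at the start none of L is dissolved
- run time (flask): 15 h

While Q stands near its charge, L has a half-life of 1.1 min against Q, shorter than the 21.0 min of gas transfer. So dissolved L stays low and transfer is the rate-limiting step. This gives my quantity, the charge time: the time the gas, at full drive into an empty solution, needs to deliver one L for every Q charged, the charge divided by transfer coefficient times saturation.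

charge time = 7.31 h

This flask's charge time is shorter than the reading time, so I count Q.L as the whole charge at that moment and let L then attack it. The neighbour with 0.25 M of Q has a charge time of 18.3 h, longer than the reading time, so it should still be in the first stage, with about 17.9% of its Q unreacted.

In this flask, L settles with a half-time of 11.9 min, shorter than the 7.69 h that remain, so I freeze it where transfer balances loss onto Q.L, leaving L2 aside:

share of saturation = 56.9%

Q.L then decays pseudo-first-order at that frozen L for the remaining time:

y = 63.5%

With Q.L down to that level, the same balance gives:

sat = 67.5%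

The forecast gives 65% and 64%, holding that “transfer balances mainly consumption by the remaining Q.L”.

The flask gives 64.8% and 64.1%. Its Q passes the run-out mark at 9.81 h, which is 1.34 charge times. The neighbour with 0.25 M of Q keeps 24% of its charge at 15 h, against my 17.9%, and holds Q.L at 73.4%. At 15 h this flask has Q at 0%, Q.L at 64.8% and L.Q.L at 35.2%, and it is not at rest. Left until 150 h, it shows Q.L at 0%, L.Q.L at >99.9%, L at 92.1% of saturation, and L2 risen from 1.38% to 69.9% of the charge.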